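The 4 questions on the blue flask ask for 3 times and 1 amount, and for the amount I follow a molecule of substrate and ask its chance of reaching target.

| flask | substrate | remark | time |
|---|---|---|---|
| blue | 1.5 M | the very flask that is asked about, followed so far |  |
| grey | 1 M | run made earlier |  |
| flask | 1.5 M |  | 4.0 d |

| run | time / h | target / % |
|---|---|---|
| blue | 5.00 | 12.5 |
| blue | 8.00 | 16.5 |
| blue | 12.0 | 18.4 |
| blue | 15.0 | 18.4 |
| blue | 25.0 | 18.8 |
| blue | 40.0 | 17.0 |
| grey | 5.00 | 13.8 |
| grey | 8.00 | 17.2 |
| grey | 12.0 | 19.5 |
| grey | 15.0 | 21.0 |
| grey | 25.0 | 21.4 |
| grey | 40.0 | 18.7 |

(readings scatter by 0.5 percentage points)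

1. the moment within 4.0 d at which there is most target
2. the amount of target, in percent of the substrate charged, at that time
3. earliest time at which at least nineteen twentieths of that best amount are there, in d
4. latest time at which they still are, in d

- the numbers in the tables scatter by 0.5 percentage points (one standard deviation)

Two settings could be turned. Time comes first: by hand, a longer run gives target longer to form and longer to go on. The blue readings stand at 18.8% after 25.0 h and 17.0% after 40.0 h, so I look for the top inside the readings. I commit to a top near 18.8%, between 12.0 h and 25.0 h.

Amount comes next: if one way off takes two molecules of substrate at once, a molecule's odds against target should grow in a straight line with [substrate]. The readings do lean that way, since the grey run at 1 M reads 21.4%, higher than blue. Between the two tops the inverse yield rises by 1.29 /M, a reading with their scatter. I call this slope the crowding cost, the concentration term of a selectivity factor. Multiplied by [substrate], it counts the molecules lost the crowded way per molecule of target, so at the blue top I reckon 36.4% of the charge gone that way. This takes two readings and the two charges.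

The forecast gives 19% at 0.8 d, with the window from 0.5 d to 1.27 d, holding that “stronger substrate costs selectivity”.

The flask gives 18.8% at 0.836 d, with the window from 0.511 d to 1.38 d.

    substrate ⇌ isomer of the product A (K = 7.30, k = 0.0250 /h)
    2 substrate → self-condensation product (k = 0.0630 /M/h)
    substrate ⇌ isomer of the product B (K = 12.0, k = 0.0380 /h)
    substrate ⇌ target (K = 2.70, k = 0.0460 /h)

In the blue flask, substrate goes forward to isomer of the product B at 0.20 of its rate of use into self-condensation product at the start, and that ratio has risen to 0.69 after 0.251 d. At the best time self-condensation product holds 43.1% of the charge, against the 36.4% reckoned from the crowding cost of 1.29 /M. In the neighbour flask with 0.60 M of substrate, that cost gives a top of 24.1%, and the flask reaches 24.5%.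

Readings and results come from a simulation from invented constants.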